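## Structural features

The target (22) is two 7-methoxycoumarin units joined by a 3,6-dimethylcyclohex-2-ene (ring C). C1' of ring C is bonded directly to C6 of coumarin A, and the quaternary C6' carries a methyl group and an (E)-ethenyl bridge (C7'=C8') to C8 of coumarin B. C1' (tertiary, benzylic and allylic) and C6' (quaternary) are adjacent stereocentres, both S, with coumarin A and the styryl arm cis on ring C. The fragile groups are the two coumarin lactones (open to hydride, alkoxide and carbanion attack and to conjugate addition at C4), the acid-sensitive trisubstituted C2'=C3' alkene and the E-styrene. The real difficulty is the pair C1'/C6': a quaternary carbon next to a hindered benzylic carbon, needed in one relative and one absolute configuration, with no heteroatom left on ring C to steer it. C8 of coumarin B is flanked by the methoxy group and the ring oxygen, so this unit is best attached last. The key step uses the fact that the C1'–C6' bond is allylic to C2'=C3' and that C7' can be a carboxyl carbon. The acid C7'(=O)–C6'–C1'–C2'=C3' is then the product of a [3,3] shift of a ketene acetal whose oxygen sat on C3'. Because C6' and C3' are linked through C5'–C4', that ketene acetal belongs to a δ-lactone carrying the coumarin A styryl group on its carbinol carbon.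

## Logic of the disconnections

22 ⇒ 18 + 21. The C8'–C8 bond between the ethenyl bridge and coumarin B is cut. It needs no stereocentre and puts the shielded C8 position at the end of the route. The forward Heck arylation must pick the monosubstituted alkene of 18 and give only the E alkene; quaternary C6' secures this because it offers no β-hydrogen.

18 ⇒ 17. The C7'=C8' bond is cut back to a formyl group on C6'. This restores the carbonyl that the [3,3] retron needs. The forward step is a one-carbon olefination of a hindered, non-enolisable aldehyde that must spare the coumarin lactone.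

17 ⇒ 15 (through 16). Only the oxidation level of C7' changes; the acid is the direct product of the sigmatropic step. The forward step must stop a hydride reduction at the aldehyde beside an aryl lactone.

15 ⇒ 12 (through 14 and 13). The C1'–C6' bond is cut and the C3'–O bond restored. This removes ring C and both stereocentres at once and leaves a single tertiary carbinol centre. The forward step must enolise the δ-lactone beside coumarin A, rearrange faster than the allylic C–O bond ionises, and start from a pure E alkene. The bridge that ties the two termini of the six-atom array is the two-carbon unit C4–C5 of the lactone, which excludes a chair.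

12 ⇒ 6 + 11. The C=C bond between the lactone and coumarin A is cut by carbonyl olefination. An arylation of a 6-vinyl lactone with zerovalent palladium was ruled out: tertiary allylic carboxylates ionise to π-allyl complexes and β-acyloxy elimination competes. The cut gives an achiral aryl phosphonate and a small chiral aldehyde. The phosphonate anion must add to the aldehyde faster than it deprotonates the lactone.

6 ⇒ 5 ⇒ 4. The aldehyde is taken back to the alcohol and the lactone C–O bond is opened to an acyclic diol ester. Ring closure must go through the tertiary hydroxyl (six-membered) and not the primary one (seven-membered).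

4 ⇒ 2 + 3, and 2 ⇒ 1. The C3–C4 bond of the hexanoate chain is cut into a β-hydroxyalkyl radical and an acrylate acceptor; the iodide comes from an epoxide. This places the only stereocentre that matters in a bought, epoxidation-derived building block. Asymmetric dihydroxylation of a 1,1-dialkylethylene was set aside because that olefin class gives only moderate enantioselectivity. The later intermediates are C3-epimer mixtures that cannot be enriched by crystallisation, and the key step can only pass on the purity it receives. Radical addition must outrun direct reduction; the carbinol centre is never a reaction site.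

11 ⇒ 10 ⇒ 9 ⇒ 8 ⇒ 7. The C–P, C–Br and O–CH3 bonds and then the pyranone ring (C4–C4a and O1–C2) are cut. In 7 the methyl group already sits on the carbon that becomes C6, so the position of the benzylic handle is fixed by the starting material. Bromination must be benzylic and not nuclear.

21 ⇒ 20 ⇒ 19. The O–CH3 and C8–I bonds are cut. Iodination must go to C8 and not to C6 or C3.

## Other disconnections considered

Alternative 1: The cut is in the benzene ring of coumarin A (C4a–C5). Ring C, already carrying both stereocentres and a vinyl group on C6', would bear the acetal-masked 3,5-dioxo ester chain of A2 on C1'. Acid would free the aldehyde, the active methylene would condense with it, and dehydration and enolisation would give resorcylate A1.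
- In its favour: aromatisation drives the closure, there is no stereochemical demand, the oxygen pattern is unambiguous, and the hydrogen-bonded 2-hydroxyl allows selective 4-O-methylation. No aryl lactone is present while strong bases are used; on this point it is better than the chosen plan.
- Against it: it builds a ring that can be bought as a resorcinol and leaves C1'/C6' to some other method. The polycarbonyl chain can also close to pyranones or by C-acylation. After A1 there remain methylation, ester-to-aldehyde adjustment, pyranone closure and the whole coumarin B attachment.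
- Comparison: on structure the chosen plan spends its key step on ring C and both stereocentres, Alternative 1 on an achiral ring. On mechanism the two closures are equally dependable. On step economy Alternative 1 is clearly longer.

Alternative 2: The cut is at C2'=C3'. The open-chain diene aldehyde A4 would be closed by the second-generation Grubbs catalyst RuCl2(=CHPh)(H2IMes)(PCy3) with loss of ethene to give A3, which is identical with 17. A4 would come from a stereoconvergent α-allylation of racemic 2,5-dimethylhex-5-enal with a racemic branched allyl electrophile of coumarin A, for example with [Ir(cod)Cl]2, a chiral ligand and a chiral amine.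
- In its favour: A3 is already at the aldehyde level, which saves step 11; this is better than the chosen plan. Metathesis to a cyclohexene needs neither a strong base nor an ionisable C–O bond and is at least the equal of the sigmatropic step in robustness. Both stereocentres would be set catalytically.
- Against it: the quaternary carbon would be formed in an acyclic intermolecular step whose two alkyl groups (methyl and a homoallyl chain) differ little, so the geometry of the enamine or enolate, and with it the relative configuration, is weakly controlled. The ortho-methoxy aryl allyl partner is an untested electrophile for branched selectivity. The metathesis must join a 1,1-disubstituted alkene to a vinyl group next to a congested centre.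
- Comparison: the chosen plan takes the relative configuration from a tether-enforced boat and the absolute configuration from one bought centre, while Alternative 2 needs reagent control for both. Alternative 2 could be shorter.

Alternative 3: The cut is in the benzene ring of coumarin B. The methoxyenyne A6 would react with the vinylketene from cyclobutenone A7 by [2+2] addition, four-electron ring opening, six-electron closure and tautomerisation to give phenol A5. Ortho-formylation and pyranone closure would follow.
- In its favour: the 1,2,3-substitution pattern (hydroxyl, vinyl link, methoxy) follows from the mechanism, and no coupling at a doubly ortho-substituted arene carbon is needed. On that point it is the equal or the better of the Heck reaction in step 15.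
- Against it: A6 can only be made from 17 by an alkynyl ether olefination, so ring C still needs its own key step. Ynol ethers and A7 are labile, and the annulation needs heat in the presence of a second alkene and coumarin A. After A5, two further steps are needed, where the chosen plan attaches a two-step aryl iodide in one.
- Comparison: on structure it solves the easier half of the molecule. On mechanism it is elegant but thermally demanding. On step economy it is longer.

Key step: step 10

Assumption: 1 is used as the commercial, enantiomerically enriched epoxide (if needed, upgraded once at the start by recrystallising its 4-nitrobenzoate); no step before step 10 touches that centre.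

Remark: CIP analysis gives (1'S,6'S) for 22, (1R,2R) for 15 and (6S) for 12. These are mutually consistent through the boat transition state, and the descriptor changes along the route come from priority changes only.

## Route

Step 1
Reactants: 1 [(2R)-2-methyloxiran-2-yl]methanol ((R)-2-methylglycidol)
Product: 2 (2R)-3-iodo-2-methylpropane-1,2-diol
Conditions: LiI, AcOH, THF, 0 → 23 °C
Reagents that add atoms: lithium iodide, [Li+].[I-]
Why: Iodide opens the acid-activated 2,2-disubstituted epoxide by SN2 attack at the unhindered CH2 (regioselective halohydrin formation). The quaternary stereocentre is not a reaction site and keeps its configuration.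

Step 2
Reactants: 2 (2R)-3-iodo-2-methylpropane-1,2-diol; 3 methyl 2-methylprop-2-enoate (methyl methacrylate)
Product: 4 methyl (2RS,5S)-5,6-dihydroxy-2,5-dimethylhexanoate
Conditions: Bu3SnH (slow addition), AIBN (cat.), 3 (5 equiv), PhH, 80 °C
Reagents that add atoms: none
Why: Giese reaction: the stannyl radical abstracts iodine, the primary β-hydroxyalkyl radical adds to the CH2 terminus of the electron-poor alkene, and Bu3SnH reduces the α-ester radical. The carbinol centre is untouched, and the new C2 centre forms as both epimers, which does not matter because it becomes sp2 in step 10.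

Step 3
Reactants: 4 methyl (2RS,5S)-5,6-dihydroxy-2,5-dimethylhexanoate
Product: 5 (3RS,6S)-6-(hydroxymethyl)-3,6-dimethyloxan-2-one
Conditions: TsOH·H2O (cat.), PhMe, 60 °C, 4 Å molecular sieves
Reagents that add atoms: none
Why: Acid-catalysed transesterification closes the six-membered lactone on the tertiary hydroxyl, which is favoured over the seven-membered ring through the primary hydroxyl and helped by the fully substituted carbinol carbon. Removal of methanol drives the equilibrium.

Step 4
Reactants: 5 (3RS,6S)-6-(hydroxymethyl)-3,6-dimethyloxan-2-one
Product: 6 (2S,5RS)-2,5-dimethyl-6-oxooxane-2-carbaldehyde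
Conditions: Dess–Martin periodinane, CH2Cl2, 23 °C
Reagents that add atoms: none
Why: Dess–Martin oxidation of the primary alcohol stops at the aldehyde under neutral conditions. The α-carbon is quaternary, so the stereocentre cannot epimerise.

Step 5
Reactants: 7 4-methylbenzene-1,3-diol (4-methylresorcinol)
Product: 8 7-hydroxy-6-methyl-2H-chromen-2-one
Conditions: malic acid, conc. H2SO4, 100 °C
Reagents that add atoms: malic acid, OC(CC(=O)O)C(=O)O
Why: Pechmann condensation: malic acid gives formylacetic acid in hot sulfuric acid, which attacks the only free ring position activated by both hydroxyls (ortho to one, para to the other) and lactonises. The methyl group therefore ends on C6.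

Step 6
Reactants: 8 7-hydroxy-6-methyl-2H-chromen-2-one
Product: 9 7-methoxy-6-methyl-2H-chromen-2-one
Conditions: MeI, K2CO3, acetone, reflux
Reagents that add atoms: iodomethane, CI
Why: Williamson O-methylation of the phenol; the coumarin lactone is stable to K2CO3 in acetone.

Step 7
Reactants: 9 7-methoxy-6-methyl-2H-chromen-2-one
Product: 10 6-(bromomethyl)-7-methoxy-2H-chromen-2-one
Conditions: NBS, AIBN (cat.), PhCF3, 90 °C
Reagents that add atoms: N-bromosuccinimide, O=C1CCC(=O)N1Br
Why: Wohl–Ziegler benzylic bromination by a radical chain in a non-polar solvent, which disfavours ionic bromination of the ring or of C3.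

Step 8
Reactants: 10 6-(bromomethyl)-7-methoxy-2H-chromen-2-one
Product: 11 diethyl [(7-methoxy-2-oxo-2H-chromen-6-yl)methyl]phosphonate
Conditions: P(OEt)3, 130 °C
Reagents that add atoms: triethyl phosphite, CCOP(OCC)OCC
Why: Michaelis–Arbuzov reaction of a reactive benzylic bromide; bromoethane distils off.

Step 9
Reactants: 6 (2S,5RS)-2,5-dimethyl-6-oxooxane-2-carbaldehyde; 11 diethyl [(7-methoxy-2-oxo-2H-chromen-6-yl)methyl]phosphonate
Product: 12 (3RS,6S)-6-[(E)-2-(7-methoxy-2-oxo-2H-chromen-6-yl)ethenyl]-3,6-dimethyloxan-2-one
Conditions: 11, KN(SiMe3)2, THF, −78 °C; then 6, −78 → 0 °C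
Reagents that add atoms: none
Why: Horner–Wadsworth–Emmons olefination of a non-enolisable aldehyde with an aryl-stabilised phosphonate anion; reversible addition and syn-elimination from the more stable adduct give the E alkene. No palladium is involved, so the tertiary allylic lactone cannot ionise, and the stereocentre is not touched.

Step 10
Reactants: 12 (3RS,6S)-6-[(E)-2-(7-methoxy-2-oxo-2H-chromen-6-yl)ethenyl]-3,6-dimethyloxan-2-one
Product: 15 (1R,2R)-2-(7-methoxy-2-oxo-2H-chromen-6-yl)-1,4-dimethylcyclohex-3-ene-1-carboxylic acid, via silyl ketene acetal 13 (not isolated), via trimethylsilyl ester 14 (not isolated)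
Conditions: LiN(SiMe3)2, Me3SiCl, Et3N, THF, −78 → 23 °C; PhMe, 100 °C; 1 M HCl, THF, 23 °C
Reagents that add atoms: none
Why: LiN(SiMe3)2 removes the only enolisable proton of 12 (C3–H of the δ-lactone; coumarin A has none) with Me3SiCl already present, so the enolate is O-silylated as it forms and both C3 epimers give the same cyclic ketene acetal 13. On heating, 13 undergoes the [3,3]-sigmatropic Ireland–Claisen shift of the array C3=C2–O1–C6–CH=CH(Ar): C3 bonds to the aryl-bearing alkene carbon (the C1'–C6' bond) while O1–C6 breaks and C2'=C3' appears, giving silyl ester 14, which the acidic work-up hydrolyses to 15. The closest known reaction type is the Ireland–Claisen rearrangement of silyl ketene acetals of 6-alkenyl δ-lactones to cyclohex-3-enecarboxylic acids. Ring C closes by the C–C bond formation itself; because the two termini of the array (C3 and C6) are tied by the two-carbon bridge C4–C5, the six atoms can only adopt a boat, as in a bicyclo[2.2.2]octane, with the styryl group axial. The quaternary centre C6' is set by suprafacial bonding on the ketene acetal face that carries the axial styryl group, which the (6S) carbinol centre fixes. C1' is set by the E geometry of the styrene, which in the boat turns the aryl group towards the C2–O1 bridge and so cis to the carboxyl carbon. The step needs chemoselective enolisation (coumarin A has no acidic proton, and the silyl chloride trap is present from the start), complete chirality transfer (a concerted, tether-enforced path) and a geometrically pure E alkene (from step 9). The new C=O bond and the trisubstituted ring alkene pay for the loss of styrene conjugation.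

Step 11
Reactants: 15 (1R,2R)-2-(7-methoxy-2-oxo-2H-chromen-6-yl)-1,4-dimethylcyclohex-3-ene-1-carboxylic acid
Product: 17 (1R,2R)-2-(7-methoxy-2-oxo-2H-chromen-6-yl)-1,4-dimethylcyclohex-3-ene-1-carbaldehyde, via acid chloride 16 (not isolated)
Conditions: (COCl)2, DMF (cat.), CH2Cl2, 0 → 23 °C; evaporate; LiAlH(OtBu)3, THF, −78 °C
Reagents that add atoms: none
Why: Partial reduction of an acyl chloride: the hindered, weakly reducing LiAlH(OtBu)3 attacks the acyl chloride at −78 °C much faster than the neopentyl-type aldehyde, the aryl lactone or the alkene. The quaternary α-carbon excludes epimerisation.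

Step 12
Reactants: 17 (1R,2R)-2-(7-methoxy-2-oxo-2H-chromen-6-yl)-1,4-dimethylcyclohex-3-ene-1-carbaldehyde
Product: 18 6-[(1S,6S)-6-ethenyl-3,6-dimethylcyclohex-2-en-1-yl]-7-methoxy-2H-chromen-2-one
Conditions: Ph3PCH3Br, KN(SiMe3)2, THF, 0 °C; then 17, −78 → 23 °C
Reagents that add atoms: methyltriphenylphosphonium bromide, C[P+](c1ccccc1)(c1ccccc1)c1ccccc1.[Br-]
Why: Wittig methylenation: the aldehyde is far more electrophilic than the coumarin carbonyl and has no α-hydrogen, so the unstabilised ylide reacts only there. The stereocentres are not involved (descriptors change by priority only).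

Step 13
Reactants: 19 7-hydroxy-2H-chromen-2-one (umbelliferone)
Product: 20 7-hydroxy-8-iodo-2H-chromen-2-one
Conditions: I2, KI, 20% aq. NH3, 23 °C; then dil. HCl
Reagents that add atoms: iodine, II
Why: Electrophilic iodination of the phenoxide: C8, ortho to the oxygen and between the two oxygen substituents, is the most nucleophilic position of this coumarin, as in its other ortho-selective substitutions.

Step 14
Reactants: 20 7-hydroxy-8-iodo-2H-chromen-2-one
Product: 21 8-iodo-7-methoxy-2H-chromen-2-one
Conditions: MeI, K2CO3, acetone, reflux
Reagents that add atoms: iodomethane, CI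
Why: Williamson O-methylation of the phenol; the aryl iodide and the lactone are inert.

Step 15
Reactants: 18 6-[(1S,6S)-6-ethenyl-3,6-dimethylcyclohex-2-en-1-yl]-7-methoxy-2H-chromen-2-one; 21 8-iodo-7-methoxy-2H-chromen-2-one
Product: 22 7-methoxy-6-[(1S,6S)-6-[(E)-2-(7-methoxy-2-oxo-2H-chromen-8-yl)ethenyl]-3,6-dimethylcyclohex-2-en-1-yl]-2H-chromen-2-one
Conditions: Pd(OAc)2 (5 mol %), Bu4NCl, NaHCO3, DMF, 80 °C
Reagents that add atoms: none
Why: Mizoroki–Heck reaction under ligand-free phase-transfer conditions: zerovalent palladium adds oxidatively to the aryl iodide, the only monosubstituted alkene inserts with the aryl group going to the terminal carbon, and β-hydride elimination can use only the benzylic hydrogens because C6' is quaternary, so only the E-styrene forms. Heck arylations of 8-iodocoumarins with alkenes on a fully substituted carbon are established, and the stereocentres are not involved.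

## Compound list

1 | [(2R)-2-methyloxiran-2-yl]methanol ((R)-2-methylglycidol) | C[C@@]1(CO)CO1 | starting material
2 | (2R)-3-iodo-2-methylpropane-1,2-diol | C[C@@](O)(CO)CI | intermediate
3 | methyl 2-methylprop-2-enoate (methyl methacrylate) | C=C(C)C(=O)OC | starting material
4 | methyl (2RS,5S)-5,6-dihydroxy-2,5-dimethylhexanoate | COC(=O)C(C)CC[C@@](C)(CO)O | intermediate
5 | (3RS,6S)-6-(hydroxymethyl)-3,6-dimethyloxan-2-one | CC1CC[C@@](C)(CO)OC1=O | intermediate
6 | (2S,5RS)-2,5-dimethyl-6-oxooxane-2-carbaldehyde | CC1CC[C@@](C)(C=O)OC1=O | intermediate
7 | 4-methylbenzene-1,3-diol (4-methylresorcinol) | Cc1ccc(O)cc1O | starting material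
8 | 7-hydroxy-6-methyl-2H-chromen-2-one | Cc1cc2ccc(=O)oc2cc1O | intermediate
9 | 7-methoxy-6-methyl-2H-chromen-2-one | Cc1cc2ccc(=O)oc2cc1OC | intermediate
10 | 6-(bromomethyl)-7-methoxy-2H-chromen-2-one | BrCc1cc2ccc(=O)oc2cc1OC | intermediate
11 | diethyl [(7-methoxy-2-oxo-2H-chromen-6-yl)methyl]phosphonate | CCOP(=O)(OCC)Cc1cc2ccc(=O)oc2cc1OC | intermediate
12 | (3RS,6S)-6-[(E)-2-(7-methoxy-2-oxo-2H-chromen-6-yl)ethenyl]-3,6-dimethyloxan-2-one | CC1CC[C@@](C)(/C=C/c2cc3ccc(=O)oc3cc2OC)OC1=O | intermediate
13 | 6-[(E)-2-{(2S)-2,5-dimethyl-6-[(trimethylsilyl)oxy]-3,4-dihydro-2H-pyran-2-yl}ethenyl]-7-methoxy-2H-chromen-2-one | CC1=C(O[Si](C)(C)C)O[C@](C)(/C=C/c2cc3ccc(=O)oc3cc2OC)CC1 | intermediate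
14 | trimethylsilyl (1R,2R)-2-(7-methoxy-2-oxo-2H-chromen-6-yl)-1,4-dimethylcyclohex-3-ene-1-carboxylate | COc1cc2oc(=O)ccc2cc1[C@H]1C=C(C)CC[C@@]1(C)C(=O)O[Si](C)(C)C | intermediate
15 | (1R,2R)-2-(7-methoxy-2-oxo-2H-chromen-6-yl)-1,4-dimethylcyclohex-3-ene-1-carboxylic acid | COc1cc2oc(=O)ccc2cc1[C@H]1C=C(C)CC[C@@]1(C)C(=O)O | intermediate
16 | (1R,2R)-2-(7-methoxy-2-oxo-2H-chromen-6-yl)-1,4-dimethylcyclohex-3-ene-1-carbonyl chloride | COc1cc2oc(=O)ccc2cc1[C@H]1C=C(C)CC[C@@]1(C)C(=O)Cl | intermediate
17 | (1R,2R)-2-(7-methoxy-2-oxo-2H-chromen-6-yl)-1,4-dimethylcyclohex-3-ene-1-carbaldehyde | COc1cc2oc(=O)ccc2cc1[C@H]1C=C(C)CC[C@@]1(C)C=O | intermediate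
18 | 6-[(1S,6S)-6-ethenyl-3,6-dimethylcyclohex-2-en-1-yl]-7-methoxy-2H-chromen-2-one | COc1cc2oc(=O)ccc2cc1[C@H]1C=C(C)CC[C@@]1(C)C=C | intermediate
19 | 7-hydroxy-2H-chromen-2-one (umbelliferone) | O=c1ccc2ccc(O)cc2o1 | starting material
20 | 7-hydroxy-8-iodo-2H-chromen-2-one | O=c1ccc2ccc(O)c(I)c2o1 | intermediate
21 | 8-iodo-7-methoxy-2H-chromen-2-one | COc1ccc2ccc(=O)oc2c1I | intermediate
22 | 7-methoxy-6-[(1S,6S)-6-[(E)-2-(7-methoxy-2-oxo-2H-chromen-8-yl)ethenyl]-3,6-dimethylcyclohex-2-en-1-yl]-2H-chromen-2-one | COc1cc2oc(=O)ccc2cc1[C@H]1C=C(C)CC[C@@]1(C)/C=C/c1c(OC)ccc2ccc(=O)oc12 | target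

## Step count and least certain steps

Total step count: 15. Longest linear sequence: 9 steps (steps 1–4, 9–12 and 15 from 1; equally steps 5–12 and 15 from 7).

**Step 10 (key step).** The most likely failure is attack of the amide base or of the lactone enolate on coumarin A (conjugate addition at C4 or at the lactone carbonyl) before O-silylation is complete, because an unhindered aryl enoate shares the flask with the enolate. A second risk is heterolysis of the tertiary allylic C–O bond during heating.

The fallback sets out from 6 and returns at 15; it carries an aryl group without a lactone through the ring contraction and completes coumarin A afterwards.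
- Aldehyde 6 would be olefinated (KN(SiMe3)2, THF) with diethyl [(2,4-dimethoxyphenyl)methyl]phosphonate F1, made in one step from commercial (2,4-dimethoxyphenyl)methanol with P(OEt)3 and ZnI2. This gives (3RS,6S)-6-[(E)-2-(2,4-dimethoxyphenyl)ethenyl]-3,6-dimethyloxan-2-one F2.
- F2 would be enolised with LiN(iPr)2/Me3SiCl and rearranged as in step 10 to (1R,2R)-2-(2,4-dimethoxyphenyl)-1,4-dimethylcyclohex-3-ene-1-carboxylic acid F3.
- Vilsmeier–Haack formylation (POCl3, DMF; aqueous NaOAc) at the position para to the 2-methoxy group would give (1R,2R)-2-(5-formyl-2,4-dimethoxyphenyl)-1,4-dimethylcyclohex-3-ene-1-carboxylic acid F4.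
- BCl3 at low temperature would cleave only the methyl ether ortho to the formyl group to give (1R,2R)-2-(5-formyl-4-hydroxy-2-methoxyphenyl)-1,4-dimethylcyclohex-3-ene-1-carboxylic acid F5.
- Wittig reaction with ethyl (triphenylphosphoranylidene)acetate in hot N,N-diethylaniline (olefination, alkene isomerisation, lactonisation) would close the pyranone and give 15.

**Step 9.** The most likely failure is loss of the adduct before elimination. The new alkoxide sits next to the carbon bearing the lactone oxygen and can take over the acyl group, or the benzylic carbanion can deprotonate the lactone α-position, because elimination from aryl-stabilised adducts is slow at low temperature.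

The fallback sets out from 6 and 11 and returns at 12.
- Methylenation of 6 (Ph3PCH3Br, KN(SiMe3)2) would give (3RS,6S)-6-ethenyl-3,6-dimethyloxan-2-one F6.
- Olefination of monomeric formaldehyde with the anion of 11 would give 6-ethenyl-7-methoxy-2H-chromen-2-one F7.
- Cross-metathesis of F6 and F7 with the second-generation Hoveyda–Grubbs catalyst RuCl2(=CH-2-iPrOC6H4)(H2IMes) in toluene at 60 °C would give the E alkene 12. Ruthenium carbenes do not ionise allylic esters.

**Step 11.** The most likely failure is over-reduction of the aldehyde to the primary alcohol, or hydride attack on the coumarin lactone, because the hindered acyl chloride reacts slowly and unreacted hydride builds up. The fallback sets out from 16 and returns at 17. NaBH4 in THF at 0 °C would reduce 16 fully to 6-[(1S,6R)-6-(hydroxymethyl)-3,6-dimethylcyclohex-2-en-1-yl]-7-methoxy-2H-chromen-2-one F8, and Dess–Martin periodinane would reoxidise F8 to 17.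

**Step 15.** The most likely failure is slow insertion of the alkene on its fully substituted carbon into the doubly ortho-substituted arylpalladium species. Catalyst decay, reductive loss of iodine or arylation of a coumarin double bond would then take over.

The fallback sets out from 17 (bypassing 18) and returns at 22.
- Olefination of 17 with CrCl2 (divalent chromium), LiI and 2-(dichloromethyl)-4,4,5,5-tetramethyl-1,3,2-dioxaborolane would give 7-methoxy-6-[(1S,6S)-3,6-dimethyl-6-[(E)-2-(4,4,5,5-tetramethyl-1,3,2-dioxaborolan-2-yl)ethenyl]cyclohex-2-en-1-yl]-2H-chromen-2-one F9.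
- Suzuki–Miyaura coupling of F9 with 21 (Pd(PPh3)4, K3PO4, dioxane/H2O, 80 °C), followed by mildly acidic work-up to re-close any opened lactone, would give 22 with the E geometry fixed in the boronate.

## Further compounds

F1 | step 10 | diethyl [(2,4-dimethoxyphenyl)methyl]phosphonate | CCOP(=O)(OCC)Cc1ccc(OC)cc1OC
F2 | step 10 | (3RS,6S)-6-[(E)-2-(2,4-dimethoxyphenyl)ethenyl]-3,6-dimethyloxan-2-one | CC1CC[C@@](C)(/C=C/c2ccc(OC)cc2OC)OC1=O
F3 | step 10 | (1R,2R)-2-(2,4-dimethoxyphenyl)-1,4-dimethylcyclohex-3-ene-1-carboxylic acid | COc1ccc([C@H]2C=C(C)CC[C@@]2(C)C(O)=O)c(OC)c1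
F4 | step 10 | (1R,2R)-2-(5-formyl-2,4-dimethoxyphenyl)-1,4-dimethylcyclohex-3-ene-1-carboxylic acid | COc1cc(OC)c(C=O)cc1[C@H]1C=C(C)CC[C@@]1(C)C(O)=O
F5 | step 10 | (1R,2R)-2-(5-formyl-4-hydroxy-2-methoxyphenyl)-1,4-dimethylcyclohex-3-ene-1-carboxylic acid | COc1cc(O)c(C=O)cc1[C@H]1C=C(C)CC[C@@]1(C)C(O)=O
F6 | step 9 | (3RS,6S)-6-ethenyl-3,6-dimethyloxan-2-one | CC1CC[C@@](C)(C=C)OC1=O
F7 | step 9 | 6-ethenyl-7-methoxy-2H-chromen-2-one | C=Cc1cc2ccc(=O)oc2cc1OC
F8 | step 11 | 6-[(1S,6R)-6-(hydroxymethyl)-3,6-dimethylcyclohex-2-en-1-yl]-7-methoxy-2H-chromen-2-one | COc1cc2oc(=O)ccc2cc1[C@H]1C=C(C)CC[C@@]1(C)CO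
F9 | step 15 | 7-methoxy-6-[(1S,6S)-3,6-dimethyl-6-[(E)-2-(4,4,5,5-tetramethyl-1,3,2-dioxaborolan-2-yl)ethenyl]cyclohex-2-en-1-yl]-2H-chromen-2-one | COc1cc2oc(=O)ccc2cc1[C@H]1C=C(C)CC[C@@]1(C)/C=C/B1OC(C)(C)C(C)(C)O1
A1 | alternative 1 | methyl 5-[(1S,6S)-6-ethenyl-3,6-dimethylcyclohex-2-en-1-yl]-2,4-dihydroxybenzoate | COC(=O)c1cc([C@H]2C=C(C)CC[C@@]2(C)C=C)c(O)cc1O
A2 | alternative 1 | methyl 6-[(1R,6S)-6-ethenyl-3,6-dimethylcyclohex-2-en-1-yl]-7,7-dimethoxy-3,5-dioxoheptanoate (C6 of the chain unspecified) | COC(=O)CC(=O)CC(=O)C(C(OC)OC)[C@H]1C=C(C)CC[C@@]1(C)C=C
A3 | alternative 2 | (1R,2R)-2-(7-methoxy-2-oxo-2H-chromen-6-yl)-1,4-dimethylcyclohex-3-ene-1-carbaldehyde (identical with 17) | COc1cc2oc(=O)ccc2cc1[C@H]1C=C(C)CC[C@@]1(C)C=O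
A4 | alternative 2 | (2R)-2-[(1R)-1-(7-methoxy-2-oxo-2H-chromen-6-yl)prop-2-en-1-yl]-2,5-dimethylhex-5-enal | COc1cc2oc(=O)ccc2cc1[C@@H](C=C)[C@@](C)(CCC(C)=C)C=O
A5 | alternative 3 | 6-[(1S,6S)-6-[(E)-2-(2-hydroxy-6-methoxyphenyl)ethenyl]-3,6-dimethylcyclohex-2-en-1-yl]-7-methoxy-2H-chromen-2-one | COc1cc2oc(=O)ccc2cc1[C@H]1C=C(C)CC[C@@]1(C)/C=C/c1c(OC)cccc1O
A6 | alternative 3 | 7-methoxy-6-[(1S,6S)-6-[(E)-4-methoxybut-1-en-3-yn-1-yl]-3,6-dimethylcyclohex-2-en-1-yl]-2H-chromen-2-one | COc1cc2oc(=O)ccc2cc1[C@H]1C=C(C)CC[C@@]1(C)/C=C/C#COC
A7 | alternative 3 | cyclobut-2-en-1-one | O=C1CC=C1
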